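## Retrosynthetic overview

1. Feature: in the hydroxy-acid ring (C1 = CH–iPr, C4 = carbinol, C5 = CH–CO2H, C6 = CH–acrylate) the CH2O arm on C4 and the carboxyl on C5 are cis one-carbon groups on neighbouring carbons, and the C4 oxygen lies on the other face. This is the imprint of a cyclobutanone ring C4–CCl2–C(=O)–C5 cut between its two exocyclic carbons.
2. Last disconnection: the inter-half ester C–O bond, made by opening a C4 spiro-epoxide at its CH2 with the acrylic carboxylate of the butenolide half. Both partners come from this one epoxide, because base converts it (E1cB, then lactonisation) into the butenolide.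
3. Epoxide ⇐ chlorohydrin ⇐ ester/CHCl2 pair ⇐ alkoxide (haloform-type) opening of the dichlorocyclobutanone ⇐ dichloroketene [2+2] on the silyl enol ether of trans-4-isopropyl-3-vinylcyclohexanone. Side chain: vinyl → CHO → (Z)-bromoacrylate → (E)-hydroxymethylacrylate.
4. Enol ether ⇐ vinyl-copper addition with silyl trapping on (R)-4-isopropylcyclohexenone ⇐ organocatalytic Michael addition and aldol condensation of isovaleraldehyde and methyl vinyl ketone.
5. Ring order: cyclohexenone (step 2), cyclobutanone (step 4, opened in step 5), spiro-epoxide (step 15), butenolide (step 16).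

Key step: step 4

Locants and faces: each six-membered ring is numbered C1 (CH–iPr), C2, C3, C4, C5, C6 (CH–side chain). α is the face of the C1 isopropyl group and β the opposite face. TMSE = 2-(trimethylsilyl)ethyl; TBS = tert-butyldimethylsilyl.

Assumption: the diarylprolinol ether catalyst is taken to follow the usual enamine-shielding model, so the (R)-catalyst gives (R)-3; if the sense were opposite, the enantiomeric catalyst would be used.

## Route

Step 1
Reactants: 1 isovaleraldehyde; 2 methyl vinyl ketone
Product: 3 (R)-2-isopropyl-5-oxohexanal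
Conditions: (R)-2-[methoxy(diphenyl)methyl]pyrrolidine (5 mol %), ethyl 3,4-dihydroxybenzoate (20 mol %), neat, 4 °C
Reagents that add atoms: none
Why: Enamine-catalysed Michael addition of an aldehyde to an enone; the CPh2OMe group shields one face of the (E)-enamine, so attack from the open face sets the isopropyl-bearing centre (future C1) as R.

Step 2
Reactants: 3 (R)-2-isopropyl-5-oxohexanal
Product: 4 (R)-4-isopropylcyclohex-2-en-1-one
Conditions: LiOH (10 mol %), i-PrOH, rt
Reagents that add atoms: none
Why: Intramolecular aldol condensation of the methyl ketone onto the aldehyde with E1cB loss of water closes the cyclohexenone, and the mild catalytic base should leave the γ-stereocentre untouched.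

Step 3
Reactants: 4 (R)-4-isopropylcyclohex-2-en-1-one; 5 vinylmagnesium bromide
Product: 7 tert-butyl{[(3R,4R)-4-isopropyl-3-vinylcyclohex-1-en-1-yl]oxy}dimethylsilane, via bromomagnesium enolate 6 (not isolated)
Conditions: 5, CuBr·SMe2 (10 mol %), TBSCl, HMPA, THF, −78 → 0 °C
Reagents that add atoms: tert-butyldimethylsilyl chloride, CC(C)(C)[Si](C)(C)Cl
Why: Copper-catalysed conjugate addition of a Grignard reagent with silyl trapping; the vinyl group arrives anti to the neighbouring isopropyl group (C6 β, trans to C1), and O-silylation of the regiodefined enolate fixes the C4=C5 enol ether.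

Step 4
Reactants: 7 silyl enol ether; 8 trichloroacetyl chloride
Product: 10 (1S,4R,5R,6S)-8,8-dichloro-1-(tert-butyldimethylsilyloxy)-4-isopropyl-5-vinylbicyclo[4.2.0]octan-7-one (C4 β-OTBS, C4 α-CCl2, C5 α-C=O, C6 β-vinyl, C1 α-iPr), via dichloroketene 9 (not isolated)
Conditions: Zn–Cu couple, 8 (1.3 equiv, slow addition), Et2O/DME, 0 °C → rt
Reagents that add atoms: none
Why: Dichloroketene, released from 8 by zinc, adds to the electron-rich C4=C5 bond in an asynchronous [2+2] that is suprafacial on the alkene: nucleophilic C5 attacks the ketene carbonyl carbon and the dichloroenolate terminus collapses onto the silyloxy-stabilised C4; the closest known reaction type is the cycloaddition of dichloroketene with silyl enol ethers of cyclic ketones to 3-silyloxy-2,2-dichlorocyclobutanones. The four-membered ring (C4, CCl2, C=O, C5) is closed by this [2+2] and can only be cis-fused. C5 is controlled by the adjacent C6 vinyl group, the ketene approaching anti to it as electrophiles do with enolates from conjugate addition, and C4 follows from the suprafacial closure, so both new carbons are α and the C4 oxygen is β. Regiochemistry is fixed by the polarity of the enol ether, whose position is itself fixed by the enolate trapping of step 3. The chemoselectivity needed, enol ether over the monosubstituted vinyl group, rests on the far higher nucleophilicity of the enol ether and is supported by slow addition of a small excess of 8. DME binds zinc chloride and the TBS ether resists it, which should protect the adduct from Lewis-acid-induced retro-aldol opening.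

Step 5
Reactants: 10 dichlorocyclobutanone; 11 2-(trimethylsilyl)ethanol
Product: 12 TMSE ester with C1 α-iPr, C4 β-OTBS and α-CHCl2, C5 α-CO2TMSE, C6 β-vinyl
Conditions: 11 (5 equiv), NaH (0.2 equiv), THF, −20 → 0 °C; AcOH
Reagents that add atoms: none
Why: Haloform-type cleavage of a 2,2-dichlorocyclobutanone; the alkoxide adds to the strained, activated carbonyl and the adduct expels the chlorine-stabilised carbanion, which the excess alcohol protonates at once, so only the C(=O)–CCl2 bond breaks, no stereocentre is touched, and the C5 ester ends equatorial with no drive to epimerise.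

Step 6
Reactants: 12 dichloromethyl ester
Product: 13 chloromethyl ester (as 12, C4 α-CH2Cl)
Conditions: Bu3SnH (1.05 equiv, slow addition), AIBN (cat.), PhH, 80 °C
Reagents that add atoms: none
Why: Radical-chain hydrodechlorination; a gem-dichloride loses chlorine much faster than the primary chloride it forms, so one equivalent of hydride should stop at CH2Cl, and the trans relation of arm and vinyl group rules out 5-exo cyclisation.

Step 7
Reactants: 13 chloromethyl ester
Product: 15 C6 β-carbaldehyde (otherwise as 13), via secondary ozonide 14 (not isolated)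
Conditions: O3, CH2Cl2, −78 °C; Me2S, −78 °C → rt
Reagents that add atoms: ozone, [O-][O+]=O
Why: Ozonolysis with reductive work-up of the only C=C bond; the aldehyde is equatorial and trans to both neighbours, the favoured epimer, so C6 should hold.

Step 8
Reactants: 16 bromoacetyl bromide; 11 2-(trimethylsilyl)ethanol
Product: 17 2-(trimethylsilyl)ethyl bromoacetate
Conditions: pyridine, CH2Cl2, 0 °C
Reagents that add atoms: none
Why: O-acylation of the alcohol; the acyl bromide reacts far faster than the alkyl bromide.

Step 9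
Reactants: 17 TMSE bromoacetate; 18 triphenylphosphine
Product: 20 2-(trimethylsilyl)ethyl (triphenylphosphoranylidene)acetate, via phosphonium bromide 19 (not isolated)
Conditions: PhMe, rt; then aq NaOH, CH2Cl2
Reagents that add atoms: none
Why: SN2 quaternisation of the phosphine by the α-bromo ester, followed by deprotonation to the stabilised ylide.

Step 10
Reactants: 20 stabilised ylide
Product: 22 2-(trimethylsilyl)ethyl bromo(triphenylphosphoranylidene)acetate, via bromophosphonium bromide 21 (not isolated)
Conditions: Br2, CH2Cl2, 0 °C; then aq NaOH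
Reagents that add atoms: bromine, BrBr
Why: Electrophilic C-bromination of a stabilised ylide and deprotonation of the resulting salt, the standard access to α-bromo ylides.

Step 11
Reactants: 15 aldehyde; 22 bromo ylide
Product: 23 (Z)-2-bromoacrylate (C6 β-CH=C(Br)CO2TMSE, ring carbon cis to Br and trans to the ester; otherwise as 15)
Conditions: PhMe, 80 °C
Reagents that add atoms: none
Why: Wittig olefination with a stabilised α-bromo ylide, which places the ring carbon trans to the ester group and thus gives the Z bromide.

Step 12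
Reactants: 23 (Z)-bromoacrylate; 24 (tributylstannyl)methanol
Product: 25 (E)-2-(hydroxymethyl)acrylate (C6 β-CH=C(CH2OH)CO2TMSE, ring carbon cis to CH2OH; C4 β-OTBS, α-CH2Cl)
Conditions: Pd(PPh3)4 (10 mol %), dioxane, 90 °C
Reagents that add atoms: none
Why: Stille coupling of an alkenyl bromide with a hydroxymethylstannane, which proceeds with retention of alkene geometry (the descriptor changes to E only through CIP ranking); the neopentyl chloride and the silyl groups are inert to Pd(0).

Step 13
Reactants: 25 hydroxymethylacrylate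
Product: 26 chlorohydrin diol (C4 β-OH, α-CH2Cl; free allylic CH2OH)
Conditions: 48 % aq HF, MeCN, 0 °C → rt
Reagents that add atoms: none
Why: Acidic fluoride desilylation cleaves the tertiary O–Si bond, whereas the C–Si bonds of the TMSE esters need unsolvated fluoride and should survive.

Step 14
Reactants: 26 chlorohydrin diol
Product: 27 primary TBS ether (C4 β-OH still free)
Conditions: TBSCl (1.1 equiv), imidazole, CH2Cl2, 0 °C
Reagents that add atoms: tert-butyldimethylsilyl chloride, CC(C)(C)[Si](C)(C)Cl
Why: Selective silylation of the primary allylic alcohol in the presence of a hindered tertiary alcohol.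

Step 15
Reactants: 27 chlorohydrin
Product: 28 C4 spiro-epoxide (O β, CH2 α; C5 α-CO2TMSE; C6 β-(E)-CH=C(CH2OTBS)CO2TMSE)
Conditions: NaH (1.1 equiv), THF, 0 °C; pH 7 buffer
Reagents that add atoms: none
Why: Intramolecular Williamson closure (3-exo-tet) of a chlorohydrin; the C4–O bond is not broken, so C4 is retained, and O–H deprotonation with ring closure should be far faster than enolisation at C5.

Step 16
Reactants: 28 spiro-epoxide
Product: 30 butenolide (C4=C5, lactone C5–C(=O)–O–CH2–C4; C1 α-iPr; C6 β-(E)-CH=C(CH2OTBS)CO2TMSE), via lithium γ-alkoxy enoate 29 (not isolated)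
Conditions: LiHMDS (1.2 equiv), THF, −78 → −20 °C; AcOH
Reagents that add atoms: none
Why: E1cB opening of a β,γ-epoxy ester through its C5 enolate followed by lactonisation of the cis-disposed alkoxide; allylic 1,3-strain with the cis CH2OTBS group holds C6–H in the alkene plane, so γ-deprotonation of the acrylate and loss of C6 should not compete.

Step 17
Reactants: 30 protected butenolide
Product: 31 butenolide hydroxy acid, (E)-2-(hydroxymethyl)acrylic acid on C6 β
Conditions: TBAF/AcOH (1:1, 4 equiv), THF, 0 °C → rt
Reagents that add atoms: none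
Why: Fluoride-induced β-fragmentation of the TMSE ester and O-desilylation; the acetic acid buffer keeps the butenolide from being deprotonated.

Step 18
Reactants: 28 spiro-epoxide; 31 butenolide hydroxy acid
Product: 32 protected dimer (C4 β-OH, C4 α-CH2–O–acyl; A-half TMSE esters and TBS ether intact)
Conditions: 31 (1.3 equiv), Cs2CO3 (0.2 equiv), DMF, 70 °C
Reagents that add atoms: none
Why: Regioselective SN2 opening of a 2,2-disubstituted epoxide by a caesium carboxylate at the CH2 terminus; C4–O is untouched (C4 retained), the excess acid protonates the tertiary alkoxide at once, a carboxylate is far too weak a base to enolise C5, and acylation on arrival keeps the arm oxygen from lactonising onto C5.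

Step 19
Reactants: 32 protected dimer
Product: 33 CNP0071646.2 (target)
Conditions: TBAF/AcOH (1:1, 6 equiv), THF, 0 °C → rt; pH 4 buffer
Reagents that add atoms: none
Why: Buffered fluoride removes both TMSE esters by β-fragmentation at the remote silicon and the TBS ether by desilylation, without the base or acid that would endanger the inter-half ester, the butenolide or the β-hydroxy acid.

## Compound list

1 | isovaleraldehyde | CC(C)CC=O | starting material
2 | methyl vinyl ketone | CC(=O)C=C | starting material
3 | (R)-2-isopropyl-5-oxohexanal | CC(C)[C@H](C=O)CCC(C)=O | intermediate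
4 | (R)-4-isopropylcyclohex-2-en-1-one | CC(C)[C@H]1CCC(=O)C=C1 | intermediate
5 | vinylmagnesium bromide | C=C[Mg]Br | starting material
6 | bromomagnesium (3R,4R)-4-isopropyl-3-vinylcyclohex-1-en-1-olate | CC(C)[C@H]1CCC(O[Mg]Br)=C[C@@H]1C=C | intermediate
7 | TBS enol ether of trans-4-isopropyl-3-vinylcyclohexanone | CC(C)[C@H]1CCC(O[Si](C)(C)C(C)(C)C)=C[C@@H]1C=C | intermediate
8 | trichloroacetyl chloride | ClC(=O)C(Cl)(Cl)Cl | starting material
9 | dichloroketene | ClC(Cl)=C=O | intermediate
10 | fused 3-silyloxy-2,2-dichlorocyclobutanone | CC(C)[C@H]1CC[C@@]2(O[Si](C)(C)C(C)(C)C)C(Cl)(Cl)C(=O)[C@H]2[C@@H]1C=C | intermediate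
11 | 2-(trimethylsilyl)ethanol | C[Si](C)(C)CCO | starting material
12 | dichloromethyl TMSE ester | CC(C)[C@H]1CC[C@@](O[Si](C)(C)C(C)(C)C)(C(Cl)Cl)[C@@H](C(=O)OCC[Si](C)(C)C)[C@@H]1C=C | intermediate
13 | chloromethyl TMSE ester | CC(C)[C@H]1CC[C@@](O[Si](C)(C)C(C)(C)C)(CCl)[C@@H](C(=O)OCC[Si](C)(C)C)[C@@H]1C=C | intermediate
14 | secondary ozonide of 13 | CC(C)[C@H]1CC[C@@](O[Si](C)(C)C(C)(C)C)(CCl)[C@@H](C(=O)OCC[Si](C)(C)C)[C@@H]1C1OCOO1 | intermediate
15 | C6 aldehyde | CC(C)[C@H]1CC[C@@](O[Si](C)(C)C(C)(C)C)(CCl)[C@@H](C(=O)OCC[Si](C)(C)C)[C@@H]1C=O | intermediate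
16 | bromoacetyl bromide | BrCC(=O)Br | starting material
17 | TMSE bromoacetate | BrCC(=O)OCC[Si](C)(C)C | intermediate
18 | triphenylphosphine | c1ccc(cc1)P(c1ccccc1)c1ccccc1 | starting material
19 | (TMSE-oxycarbonylmethyl)triphenylphosphonium bromide | [Br-].C[Si](C)(C)CCOC(=O)C[P+](c1ccccc1)(c1ccccc1)c1ccccc1 | intermediate
20 | TMSE (triphenylphosphoranylidene)acetate | C[Si](C)(C)CCOC(=O)C=P(c1ccccc1)(c1ccccc1)c1ccccc1 | intermediate
21 | [bromo(TMSE-oxycarbonyl)methyl]triphenylphosphonium bromide | [Br-].C[Si](C)(C)CCOC(=O)C(Br)[P+](c1ccccc1)(c1ccccc1)c1ccccc1 | intermediate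
22 | TMSE bromo(triphenylphosphoranylidene)acetate | C[Si](C)(C)CCOC(=O)C(Br)=P(c1ccccc1)(c1ccccc1)c1ccccc1 | intermediate
23 | (Z)-2-bromoacrylate | CC(C)[C@H]1CC[C@@](O[Si](C)(C)C(C)(C)C)(CCl)[C@@H](C(=O)OCC[Si](C)(C)C)[C@@H]1/C=C(\Br)C(=O)OCC[Si](C)(C)C | intermediate
24 | (tributylstannyl)methanol | CCCC[Sn](CO)(CCCC)CCCC | starting material
25 | (E)-2-(hydroxymethyl)acrylate, C4 OTBS | CC(C)[C@H]1CC[C@@](O[Si](C)(C)C(C)(C)C)(CCl)[C@@H](C(=O)OCC[Si](C)(C)C)[C@@H]1/C=C(\CO)C(=O)OCC[Si](C)(C)C | intermediate
26 | chlorohydrin diol | CC(C)[C@H]1CC[C@@](O)(CCl)[C@@H](C(=O)OCC[Si](C)(C)C)[C@@H]1/C=C(\CO)C(=O)OCC[Si](C)(C)C | intermediate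
27 | chlorohydrin, primary TBS ether | CC(C)[C@H]1CC[C@@](O)(CCl)[C@@H](C(=O)OCC[Si](C)(C)C)[C@@H]1/C=C(\CO[Si](C)(C)C(C)(C)C)C(=O)OCC[Si](C)(C)C | intermediate
28 | C4 spiro-epoxide | CC(C)[C@H]1CC[C@@]2(CO2)[C@@H](C(=O)OCC[Si](C)(C)C)[C@@H]1/C=C(\CO[Si](C)(C)C(C)(C)C)C(=O)OCC[Si](C)(C)C | intermediate
29 | lithium γ-alkoxy enoate | CC(C)[C@H]1CCC(CO[Li])=C(C(=O)OCC[Si](C)(C)C)[C@@H]1/C=C(\CO[Si](C)(C)C(C)(C)C)C(=O)OCC[Si](C)(C)C | intermediate
30 | protected butenolide | CC(C)[C@H]1CCC2=C(C(=O)OC2)[C@@H]1/C=C(\CO[Si](C)(C)C(C)(C)C)C(=O)OCC[Si](C)(C)C | intermediate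
31 | butenolide hydroxy acid | CC(C)[C@H]1CCC2=C(C(=O)OC2)[C@@H]1/C=C(\CO)C(=O)O | intermediate
32 | protected dimer | CC(C)[C@H]1CC[C@@](O)(COC(=O)/C(=C/[C@H]2C3=C(CC[C@@H]2C(C)C)COC3=O)CO)[C@@H](C(=O)OCC[Si](C)(C)C)[C@@H]1/C=C(\CO[Si](C)(C)C(C)(C)C)C(=O)OCC[Si](C)(C)C | intermediate
33 | CNP0071646.2 | CC(C)[C@H]1CC[C@@](O)(COC(=O)/C(=C/[C@H]2C3=C(CC[C@@H]2C(C)C)COC3=O)CO)[C@@H](C(=O)O)[C@@H]1/C=C(\CO)C(=O)O | target

## Step count and risks

Total step count: 19. Longest linear sequence: 16 (steps 1–7 and 11–19).

**Step 4.**
- What may go wrong: dichloroketene may also add to the C6 vinyl group. Zinc chloride may strip the silyl group, after which retro-aldol opening destroys the adduct. Discrimination between the two faces may be modest.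
- Fallback: remove the competing alkene. It sets out from 4.
  - TBSOTf-promoted conjugate addition of (trimethylsilyl)ethynylzinc bromide (Et2O/THF, −40 °C), anti to the isopropyl group, should give the alkynyl silyl enol ether F1 directly.
  - The same dichloroketene cycloaddition then meets only a hindered silylalkyne as rival and should give the alkynyl dichlorocyclobutanone F2.
  - The alkoxide medium of step 5 opens the ring and also cleaves the alkynyl C–Si bond, giving the terminal-alkyne ester F3.
  - Lindlar semi-hydrogenation (H2, quinoline, EtOAc) returns to the route at 12.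

**Step 5.**
- What may go wrong: the departing dichloromethyl carbanion may expel the neighbouring silyloxide (β-elimination to a dichloromethylene group). Alternatively the alkoxide may attack silicon, after which retro-aldol cleavage of the C4–CCl2 bond removes the arm.
- Fallback: it sets out from 10 and cleaves the ring hydrolytically (LiOH, THF/H2O, 0 °C), so that water protonates the carbanion as it leaves, giving the carboxylic acid F4.
- The hindered acid is then esterified alkylatively by a Mitsunobu reaction with 11 (PPh3, DIAD, THF), where bond formation occurs at the unhindered alcohol carbon. This returns to the route at 12.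

**Step 18.**
- What may go wrong: attack at the neopentyl-type CH2 of the spiro-epoxide may be too slow at temperatures the fully functionalised epoxide tolerates. Silyl loss or base-induced isomerisation of the epoxide could then overtake the union.
- Fallback: join the halves earlier, on a robust and cheaper electrophile that can be heated harder and used in excess, and grow the A side chain afterwards. It sets out from 13.
  - Aqueous HF in MeCN gives the vinyl chlorohydrin F5, and NaH in THF gives the vinyl spiro-epoxide F6.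
  - F6 (3 equiv) with 31 and catalytic Cs2CO3 in DMF at 90–100 °C should give the vinyl dimer ester F7.
  - Lemieux–Johnson cleavage (OsO4 cat., NaIO4, 2,6-lutidine, dioxane/H2O), selective for the only electron-neutral alkene, gives the dimer aldehyde F8.
  - Wittig reaction with 22 gives the dimer (Z)-bromoacrylate F9, and Stille coupling with 24 gives the dimer bis-TMSE ester F10.
  - Buffered TBAF as in step 19 returns to the route at 33.

## Further compounds

F1 | step 4 | TBS enol ether of trans-4-isopropyl-3-[(trimethylsilyl)ethynyl]cyclohexanone | CC(C)[C@H]1CCC(O[Si](C)(C)C(C)(C)C)=C[C@@H]1C#C[Si](C)(C)C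
F2 | step 4 | alkynyl dichlorocyclobutanone | CC(C)[C@H]1CC[C@@]2(O[Si](C)(C)C(C)(C)C)C(Cl)(Cl)C(=O)[C@H]2[C@@H]1C#C[Si](C)(C)C
F3 | step 4 | terminal-alkyne dichloromethyl TMSE ester | CC(C)[C@H]1CC[C@@](O[Si](C)(C)C(C)(C)C)(C(Cl)Cl)[C@@H](C(=O)OCC[Si](C)(C)C)[C@@H]1C#C
F4 | step 5 | dichloromethyl carboxylic acid | CC(C)[C@H]1CC[C@@](O[Si](C)(C)C(C)(C)C)(C(Cl)Cl)[C@@H](C(=O)O)[C@@H]1C=C
F5 | step 18 | vinyl chlorohydrin | CC(C)[C@H]1CC[C@@](O)(CCl)[C@@H](C(=O)OCC[Si](C)(C)C)[C@@H]1C=C
F6 | step 18 | vinyl spiro-epoxide | CC(C)[C@H]1CC[C@@]2(CO2)[C@@H](C(=O)OCC[Si](C)(C)C)[C@@H]1C=C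
F7 | step 18 | vinyl dimer ester | CC(C)[C@H]1CC[C@@](O)(COC(=O)/C(=C/[C@H]2C3=C(CC[C@@H]2C(C)C)COC3=O)CO)[C@@H](C(=O)OCC[Si](C)(C)C)[C@@H]1C=C
F8 | step 18 | dimer aldehyde | CC(C)[C@H]1CC[C@@](O)(COC(=O)/C(=C/[C@H]2C3=C(CC[C@@H]2C(C)C)COC3=O)CO)[C@@H](C(=O)OCC[Si](C)(C)C)[C@@H]1C=O
F9 | step 18 | dimer (Z)-bromoacrylate | CC(C)[C@H]1CC[C@@](O)(COC(=O)/C(=C/[C@H]2C3=C(CC[C@@H]2C(C)C)COC3=O)CO)[C@@H](C(=O)OCC[Si](C)(C)C)[C@@H]1/C=C(\Br)C(=O)OCC[Si](C)(C)C
F10 | step 18 | dimer bis-TMSE ester | CC(C)[C@H]1CC[C@@](O)(COC(=O)/C(=C/[C@H]2C3=C(CC[C@@H]2C(C)C)COC3=O)CO)[C@@H](C(=O)OCC[Si](C)(C)C)[C@@H]1/C=C(\CO)C(=O)OCC[Si](C)(C)C
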